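**Retrosynthetic overview**

1. The target is read as (2S)-7,3',4'-trihydroxyflavan-(4→8)-(−)-epigallocatechin. The end game is hydrogenolysis of eight benzyl ethers, preceded by stereoretentive oxidation of a C3–B bond in the lower unit to the C3 hydroxyl.
2. Key disconnection: pyran ring C of the lower unit is opened across O1–C2 and C3–C4. Forward, this is an oxa-[4+2] cycloaddition between an ortho-quinone methide (O1=C8a–C4a=C4H2 on ring A of the lower unit, the upper flavan already attached at C8) and a Z-alkenyl boronate ArCH=CH–B (Ar = 3,4,5-tris(benzyloxy)phenyl; boron held in a chiral N-isopinocampheyl iminodiacetate cage).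
3. Enabling feature: in ring C of the lower unit, C4 is an unsubstituted benzylic CH2 ortho to the ring oxygen O1 on the 1,3,5-trioxygenated ring A, which is a latent ortho-quinone methide. C2 and C3 carry a cis aryl/oxygen pair on adjacent carbons, which maps onto a Z alkene whose C3 oxygen is masked as boron.
4. The quinone methide precursor is a phenolic Mannich base. It comes from Friedel–Crafts union of upper C4 with 3,5-bis(benzyloxy)phenol (the future lower C8). The (2S)-flavan-4-ol comes from chalcone, then flavanone, then transfer hydrogenation with kinetic resolution.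
5. Ring order: upper pyran ring first (oxa-Michael, step 2), then the interflavan bond (step 4), then the lower pyran ring last (step 10). All benzene rings are bought.

Key step: step 10

Remark on the chemistry: the target SMILES corresponds to a 2,3-cis (2R,3R) lower unit and a 2,4-trans (2S,4R) upper unit; the route is planned for exactly this isomer.

The enantiomer of the isopinocampheyl ligand is chosen, by a test cycloaddition, to expose the alkene face that leads to the (2R,3R) ring C of 21.

**Route**

Step 1
Reactants: 1 4'-(benzyloxy)-2'-hydroxyacetophenone; 2 3,4-bis(benzyloxy)benzaldehyde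
Product: 3 (E)-1-[4-(benzyloxy)-2-hydroxyphenyl]-3-[3,4-bis(benzyloxy)phenyl]prop-2-en-1-one
Conditions: KOH, EtOH, rt
Reagents that add atoms: none
Why: Claisen–Schmidt aldol condensation of the methyl ketone with the non-enolisable aldehyde, in which dehydration under thermodynamic control should give the E enone.

Step 2
Reactants: 3 the chalcone
Product: 4 racemic 7-(benzyloxy)-2-[3,4-bis(benzyloxy)phenyl]chroman-4-one
Conditions: NaOAc, EtOH, reflux
Reagents that add atoms: none
Why: Intramolecular oxa-Michael addition of the 2'-phenol (chalcone–flavanone isomerisation) closes the upper pyranone ring, with C2 formed racemic and resolved in step 3.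

Step 3
Reactants: 4 the racemic flavanone
Product: 5 (2S,4S)-7-(benzyloxy)-2-[3,4-bis(benzyloxy)phenyl]chroman-4-ol (2,4-cis)
Conditions: RuCl[(S,S)-TsDPEN](p-cymene) (1 mol%), HCO2H–Et3N (5:2), EtOAc, rt, stopped near half conversion
Reagents that add atoms: none
Why: Asymmetric transfer hydrogenation with kinetic resolution, in which the (S,S) catalyst should deliver hydride to give the 4S carbinol (by analogy with aryl alkyl ketones and 4-chromanone) and should do so quickly only for the ketone enantiomer whose C2 aryl group lies anti to the incoming hydride, so that (S)-4 gives the cis alcohol with C2 fixed as S while the (R) ketone is left behind and can be racemised with base and resubmitted.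

Step 4
Reactants: 5 the flavan-4-ol; 6 3,5-bis(benzyloxy)phenol
Product: 7 3,5-bis(benzyloxy)-2-{(2S,4R)-7-(benzyloxy)-2-[3,4-bis(benzyloxy)phenyl]chroman-4-yl}phenol
Conditions: 6 (3 equiv), BF3·OEt2 (0.3 equiv), CH2Cl2, −40 → 0 °C
Reagents that add atoms: none
Why: SN1 Friedel–Crafts alkylation in which the benzylic cation (stabilised by the ring oxygen and the 7-benzyloxy group) is attacked by a carbon ortho to the free hydroxyl of 6 (two equivalent, least hindered sites), and pseudo-axial attack on the half-chair cation with its C2 aryl group equatorial should give the 2,4-trans (4R) product, which also avoids peri strain with H5.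

Step 5
Reactants: 7 the 2-flavanyl phenol
Product: 8 3,5-bis(benzyloxy)-2-[(dimethylamino)methyl]-6-{(2S,4R)-7-(benzyloxy)-2-[3,4-bis(benzyloxy)phenyl]chroman-4-yl}phenol (Mannich base)
Conditions: Eschenmoser's salt, K2CO3, CH2Cl2, 0 °C → rt
Reagents that add atoms: Eschenmoser's salt (N,N-dimethylmethyleneiminium iodide), C=[N+](C)C.[I-]
Why: Phenol Mannich reaction in which the iminium ion is directed by the hydroxyl to the only free ortho position, which places the future methide carbon next to the one free oxygen.

Step 6
Reactants: 9 isopinocampheylamine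
Product: 10 di-tert-butyl N-(2,6,6-trimethylbicyclo[3.1.1]hept-3-yl)iminodiacetate
Conditions: BrCH2CO2tBu (2.3 equiv), K2CO3, MeCN, 70 °C
Reagents that add atoms: tert-butyl bromoacetate, BrCC(=O)OC(C)(C)C
Why: Twofold SN2 N-alkylation of the primary amine by the α-bromo ester, which leaves the four stereocentres of the pinane untouched.

Step 7
Reactants: 10 the di-tert-butyl ester
Product: 11 N-(2,6,6-trimethylbicyclo[3.1.1]hept-3-yl)iminodiacetic acid (N-isopinocampheyl iminodiacetic acid)
Conditions: TFA, CH2Cl2, rt
Reagents that add atoms: none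
Why: Acidolysis of the tert-butyl esters (loss of 2-methylpropene) should give the diacid ligand without affecting the amine or the pinane.

Step 8
Reactants: 12 3,4,5-tris(benzyloxy)benzaldehyde
Product: 13 1,2,3-tris(benzyloxy)-5-ethynylbenzene
Conditions: Ohira–Bestmann reagent, K2CO3, MeOH–THF, rt
Reagents that add atoms: Ohira–Bestmann reagent (dimethyl (1-diazo-2-oxopropyl)phosphonate), CC(=O)C(=[N+]=[N-])P(=O)(OC)OC
Why: Seyferth–Gilbert homologation in its Ohira–Bestmann form converts the aryl aldehyde into the terminal alkyne under mild basic conditions that benzyl ethers tolerate.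

Step 9
Reactants: 13 the aryl alkyne; 11 the iminodiacetic acid ligand
Product: 15 Z-2-[3,4,5-tris(benzyloxy)phenyl]ethenyl boronate of N-isopinocampheyl iminodiacetic acid (tetracoordinate boron bound to both carboxylate oxygens and datively to nitrogen), via Z-alkenyl catecholboronate 14 (not isolated)
Conditions: catecholborane, [Rh(cod)Cl]2 (1.5 mol%), P(iPr)3 (6 mol%), Et3N, cyclohexane, rt; then 11, DMSO–toluene, 80 °C, reduced pressure
Reagents that add atoms: catecholborane, B1Oc2ccccc2O1
Why: Rhodium-catalysed trans-hydroboration of the terminal alkyne (through a rhodium vinylidene, so that boron ends up cis to the aryl group) gives the Z alkenylboronate, and ligand exchange of the labile catechol ester for the iminodiacetic acid (the usual complexation that makes iminodiacetate boronates) should give the stable tetracoordinate boronate with the Z geometry kept.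

Step 10
Reactants: 8 the Mannich base; 15 the Z-alkenyl boronate (ligand of the handedness that delivers ring C as drawn)
Product: 18 octa-O-benzyl cycloadduct: (2S,4R)-7-(benzyloxy)-2-[3,4-bis(benzyloxy)phenyl]chroman-4-yl at C8 of a 5,7-bis(benzyloxy)-2-[3,4,5-tris(benzyloxy)phenyl]chroman whose C3 carries the N-isopinocampheyl iminodiacetate boron cage cis to the C2 aryl group (C2 and C3 arranged in space as in 21; 2S,3R by the CIP rules because boron ranks below carbon), via ammonium iodide 16 (not isolated), via ortho-quinone methide 17 (not isolated)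
Conditions: MeI (1.0 equiv), MeCN–THF, rt; then 15 (1.5 equiv), K2CO3 (anhydrous), 4 Å sieves, 60 °C
Reagents that add atoms: none
Why: Proposed new method: base releases NMe3 from 16 to give the electron-rich ortho-quinone methide 17, which should be taken up by the Z-alkenyl boronate in a concerted but asynchronous inverse-electron-demand oxa-[4+2] cycloaddition (a 4π O=C–C=CH2 unit on a 2π alkene) that closes the six-membered pyran ring C of the lower unit by forming C4–C3 and O1–C2 together; the closest known reaction type is the [4+2] of ortho-quinone methides from phenolic Mannich salts with styrenes to give 2-arylchromans, extended here to a β-boryl styrene that keeps its boron. Regiochemistry should follow from the polarised transition state, in which the methide carbon bonds to the boron-bearing carbon so that positive charge builds on the benzylic carbon, stabilised by the tris(benzyloxy)phenyl ring and by hyperconjugation with the C–B bond of the tetracoordinate boron (β-boron effect), before the quinone methide oxygen closes onto it. Because the tetracoordinate boron has no empty orbital, transfer of the alkenyl group from boron to the methide carbon (the usual fate of tricoordinate alkenyl boronates with these electrophiles) is shut off. Suprafacial addition across the Z alkene sets C2 and C3 cis, and the same C–B hyperconjugation should hold the C2–C3 bond against rotation if bond formation is not fully synchronous. The absolute configuration of both new centres depends on which alkene face is attacked, and this is controlled by the isopinocampheyl group on nitrogen, which sits beside the alkene in the rigid bicyclic boron cage and blocks one face (the element that is known to direct peracid epoxidation of alkenyl boronates of this ligand); the resident upper unit makes the two outcomes diastereomers, so any minor isomer can be removed by chromatography. Closure through the oxygen next to C8 (4→8 and not 4→6 linkage) is secured because only that oxygen is a free phenol in 8, the other two being benzyl ethers.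

Step 11
Reactants: 18 the cycloadduct
Product: 20 (2R,3R)-5,7-bis(benzyloxy)-8-{(2S,4R)-7-(benzyloxy)-2-[3,4-bis(benzyloxy)phenyl]chroman-4-yl}-2-[3,4,5-tris(benzyloxy)phenyl]chroman-3-ol, via boronic acid 19 (not isolated)
Conditions: aq. NaOH, H2O2 (30%), THF, 0 °C → rt
Reagents that add atoms: hydrogen peroxide, OO
Why: Hydroxide opens the boron cage and hydroperoxide oxidises the C–B bond by 1,2-migration of carbon from boron to oxygen with retention, which turns the C3 boron into the cis C3 hydroxyl (3R), the peroxide being present from the start so that oxidation outruns β-elimination of the ring oxygen.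

Step 12
Reactants: 20 the octa-O-benzyl ether
Product: 21 (2R,3R)-8-[(2S,4R)-2-(3,4-dihydroxyphenyl)-7-hydroxychroman-4-yl]-2-(3,4,5-trihydroxyphenyl)chroman-3,5,7-triol (target)
Conditions: H2 (1 atm), Pd(OH)2/C, THF–MeOH–H2O, rt, degassed solvents
Reagents that add atoms: none
Why: Catalytic hydrogenolysis of the eight benzyl ethers under mild conditions should leave the ring benzylic C–O bonds, the interflavan bond and all four stereocentres untouched and give the free polyphenol, which is handled under argon.

**Compound list**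

1 | 4'-(benzyloxy)-2'-hydroxyacetophenone | CC(=O)c1ccc(OCc2ccccc2)cc1O | starting material
2 | 3,4-bis(benzyloxy)benzaldehyde | O=Cc1ccc(OCc2ccccc2)c(OCc2ccccc2)c1 | starting material
3 | (E)-1-[4-(benzyloxy)-2-hydroxyphenyl]-3-[3,4-bis(benzyloxy)phenyl]prop-2-en-1-one | O=C(/C=C/c1ccc(OCc2ccccc2)c(OCc2ccccc2)c1)c1ccc(OCc2ccccc2)cc1O | intermediate
4 | racemic 7-(benzyloxy)-2-[3,4-bis(benzyloxy)phenyl]chroman-4-one | O=C1CC(c2ccc(OCc3ccccc3)c(OCc3ccccc3)c2)Oc2cc(OCc3ccccc3)ccc21 | intermediate
5 | (2S,4S)-7-(benzyloxy)-2-[3,4-bis(benzyloxy)phenyl]chroman-4-ol | O[C@H]1C[C@@H](c2ccc(OCc3ccccc3)c(OCc3ccccc3)c2)Oc2cc(OCc3ccccc3)ccc21 | intermediate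
6 | 3,5-bis(benzyloxy)phenol | Oc1cc(OCc2ccccc2)cc(OCc2ccccc2)c1 | starting material
7 | 3,5-bis(benzyloxy)-2-{(2S,4R)-7-(benzyloxy)-2-[3,4-bis(benzyloxy)phenyl]chroman-4-yl}phenol | Oc1cc(OCc2ccccc2)cc(OCc2ccccc2)c1[C@@H]1C[C@@H](c2ccc(OCc3ccccc3)c(OCc3ccccc3)c2)Oc2cc(OCc3ccccc3)ccc21 | intermediate
8 | 3,5-bis(benzyloxy)-2-[(dimethylamino)methyl]-6-{(2S,4R)-7-(benzyloxy)-2-[3,4-bis(benzyloxy)phenyl]chroman-4-yl}phenol | CN(C)Cc1c(OCc2ccccc2)cc(OCc2ccccc2)c([C@@H]2C[C@@H](c3ccc(OCc4ccccc4)c(OCc4ccccc4)c3)Oc3cc(OCc4ccccc4)ccc32)c1O | intermediate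
9 | isopinocampheylamine (one enantiomer; the structures do not show the hand of the isopinocampheyl group) | CC1C(N)CC2CC1C2(C)C | starting material
10 | di-tert-butyl N-(2,6,6-trimethylbicyclo[3.1.1]hept-3-yl)iminodiacetate | CC1C(N(CC(=O)OC(C)(C)C)CC(=O)OC(C)(C)C)CC2CC1C2(C)C | intermediate
11 | N-(2,6,6-trimethylbicyclo[3.1.1]hept-3-yl)iminodiacetic acid | CC1C(N(CC(=O)O)CC(=O)O)CC2CC1C2(C)C | intermediate
12 | 3,4,5-tris(benzyloxy)benzaldehyde | O=Cc1cc(OCc2ccccc2)c(OCc2ccccc2)c(OCc2ccccc2)c1 | starting material
13 | 1,2,3-tris(benzyloxy)-5-ethynylbenzene | C#Cc1cc(OCc2ccccc2)c(OCc2ccccc2)c(OCc2ccccc2)c1 | intermediate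
14 | 2-{(Z)-2-[3,4,5-tris(benzyloxy)phenyl]ethenyl}-1,3,2-benzodioxaborole | c1ccc2c(c1)OB(/C=C\c1cc(OCc3ccccc3)c(OCc3ccccc3)c(OCc3ccccc3)c1)O2 | intermediate (not isolated)
15 | Z-2-[3,4,5-tris(benzyloxy)phenyl]ethenyl boronate of N-isopinocampheyl iminodiacetic acid | CC1C([N+]34CC(=O)O[B-]3(/C=C\c3cc(OCc5ccccc5)c(OCc5ccccc5)c(OCc5ccccc5)c3)OC(=O)C4)CC2CC1C2(C)C | intermediate
16 | trimethylammonium iodide of 8 (N-methylated Mannich base) | C[N+](C)(C)Cc1c(OCc2ccccc2)cc(OCc2ccccc2)c([C@@H]2C[C@@H](c3ccc(OCc4ccccc4)c(OCc4ccccc4)c3)Oc3cc(OCc4ccccc4)ccc32)c1O.[I-] | intermediate (not isolated)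
17 | 3,5-bis(benzyloxy)-6-methylidene-2-{(2S,4R)-7-(benzyloxy)-2-[3,4-bis(benzyloxy)phenyl]chroman-4-yl}cyclohexa-2,4-dien-1-one (ortho-quinone methide) | C=C1C(OCc2ccccc2)=CC(OCc2ccccc2)=C([C@@H]2C[C@@H](c3ccc(OCc4ccccc4)c(OCc4ccccc4)c3)Oc3cc(OCc4ccccc4)ccc32)C1=O | intermediate (not isolated)
18 | octa-O-benzyl cycloadduct with the N-isopinocampheyl iminodiacetate boron cage at C3 of the lower unit, cis to the C2 aryl group | c1ccccc1COc1ccc2c(c1)O[C@H](c1ccc(OCc3ccccc3)c(OCc3ccccc3)c1)C[C@H]2c1c(OCc3ccccc3)cc(OCc3ccccc3)c2c1O[C@H](c1cc(OCc3ccccc3)c(OCc3ccccc3)c(OCc3ccccc3)c1)[C@H]([B-]34OC(=O)C[N+]3(C5CC6CC(C6(C)C)C5C)CC(=O)O4)C2 | intermediate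
19 | octa-O-benzyl dimer with a boronic acid at C3 of the lower unit, cis to the C2 aryl group | c1ccccc1COc1ccc2c(c1)O[C@H](c1ccc(OCc3ccccc3)c(OCc3ccccc3)c1)C[C@H]2c1c(OCc3ccccc3)cc(OCc3ccccc3)c2c1O[C@H](c1cc(OCc3ccccc3)c(OCc3ccccc3)c(OCc3ccccc3)c1)[C@H](B(O)O)C2 | intermediate (not isolated)
20 | (2R,3R)-5,7-bis(benzyloxy)-8-{(2S,4R)-7-(benzyloxy)-2-[3,4-bis(benzyloxy)phenyl]chroman-4-yl}-2-[3,4,5-tris(benzyloxy)phenyl]chroman-3-ol | c1ccccc1COc1ccc2c(c1)O[C@H](c1ccc(OCc3ccccc3)c(OCc3ccccc3)c1)C[C@H]2c1c(OCc3ccccc3)cc(OCc3ccccc3)c2c1O[C@H](c1cc(OCc3ccccc3)c(OCc3ccccc3)c(OCc3ccccc3)c1)[C@H](O)C2 | intermediate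
21 | (2R,3R)-8-[(2S,4R)-2-(3,4-dihydroxyphenyl)-7-hydroxychroman-4-yl]-2-(3,4,5-trihydroxyphenyl)chroman-3,5,7-triol | Oc1ccc2c(c1)O[C@H](c1ccc(O)c(O)c1)C[C@H]2c1c(O)cc(O)c2c1O[C@H](c1cc(O)c(O)c(O)c1)[C@H](O)C2 | target

**Step count and risks**

Total step count: 12. Longest linear sequence: 8 steps (steps 1–5 and 10–12, from 1 and 2 to 21).

Steps most likely to fail:

1. Step 10 (proposed new method). The quinone methide may be consumed by self-dimerisation before the hindered Z alkene reacts. Face discrimination by the boron cage may be too weak or may be opposed by the resident upper unit. A long-lived zwitterion could also let the C2–C3 bond rotate and erode the cis relationship. Fallback by known chemistry, setting out from 5 and coming back at 20: commercial (−)-epigallocatechin is benzylated on its five phenols (BnBr, K2CO3, DMF) to 5,7,3',4',5'-penta-O-benzyl-(−)-epigallocatechin F1. Friedel–Crafts coupling of 5 with F1 (TMSOTf or BF3·OEt2, CH2Cl2, −78 → −40 °C) should then occur at C8 of F1, the more nucleophilic position of 5,7-di-O-benzyl flavan-3-ols, with the same pseudo-axial attack as in step 4. This gives 20 directly, with ring C of the lower unit taken from the chiral pool instead of being built.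

2. Step 4. Alkylation may also take place at the carbon between the two benzyloxy groups or twice on the same phenol, and acid-mediated equilibration may erode the 2,4-trans selectivity. Fallback, setting out from 5 and coming back at 8: 5 is coupled under mild acid with phloroglucinol, which is symmetric so that no regiochemical question arises, to give the 2,4,6-trihydroxyphenyl flavan F2. Vilsmeier–Haack formylation (POCl3, DMF) at one of the two equivalent free ring positions gives the salicylaldehyde F3. Twofold benzylation (BnBr 2 equiv, K2CO3, acetone) should leave untouched the one hydroxyl that is both hydrogen-bonded to the aldehyde and flanked by the flavanyl group, giving the dibenzyl ether F4. Reductive amination of F4 with Me2NH and NaBH(OAc)3 then gives 8.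

3. Step 9. The Z alkenylboron species may isomerise to E during the hydroboration or during the hot ligand exchange, and the exchange may stop short of completion. Fallback, setting out from 13 and coming back at 15: 13 is deprotonated with n-BuLi and trapped with B(OiPr)3 (THF, −78 °C) to the lithium alkynyl triisopropoxyborate F5. This is transligated with 11 in hot DMSO to the alkynyl boronate of N-isopinocampheyl iminodiacetic acid F6. cis-Semihydrogenation of F6 (H2, Pd/CaCO3 poisoned with Pb(OAc)2, quinoline, EtOAc) fixes the Z geometry by syn addition of hydrogen and gives 15.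

Further compounds
F1 | step 10 | 5,7,3',4',5'-penta-O-benzyl-(−)-epigallocatechin | c1c(OCc3ccccc3)cc(OCc3ccccc3)c2c1O[C@H](c1cc(OCc3ccccc3)c(OCc3ccccc3)c(OCc3ccccc3)c1)[C@H](O)C2
F2 | step 4 | 2-{(2S,4R)-7-(benzyloxy)-2-[3,4-bis(benzyloxy)phenyl]chroman-4-yl}benzene-1,3,5-triol | Oc1cc(O)cc(O)c1[C@@H]1C[C@@H](c2ccc(OCc3ccccc3)c(OCc3ccccc3)c2)Oc2cc(OCc3ccccc3)ccc21
F3 | step 4 | 3-{(2S,4R)-7-(benzyloxy)-2-[3,4-bis(benzyloxy)phenyl]chroman-4-yl}-2,4,6-trihydroxybenzaldehyde | O=Cc1c(O)cc(O)c([C@@H]2C[C@@H](c3ccc(OCc4ccccc4)c(OCc4ccccc4)c3)Oc3cc(OCc4ccccc4)ccc32)c1O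
F4 | step 4 | 4,6-bis(benzyloxy)-3-{(2S,4R)-7-(benzyloxy)-2-[3,4-bis(benzyloxy)phenyl]chroman-4-yl}-2-hydroxybenzaldehyde | O=Cc1c(OCc2ccccc2)cc(OCc2ccccc2)c([C@@H]2C[C@@H](c3ccc(OCc4ccccc4)c(OCc4ccccc4)c3)Oc3cc(OCc4ccccc4)ccc32)c1O
F5 | step 9 | lithium triisopropoxy{[3,4,5-tris(benzyloxy)phenyl]ethynyl}borate | [Li+].CC(C)O[B-](OC(C)C)(OC(C)C)C#Cc1cc(OCc2ccccc2)c(OCc2ccccc2)c(OCc2ccccc2)c1
F6 | step 9 | [3,4,5-tris(benzyloxy)phenyl]ethynyl boronate of N-isopinocampheyl iminodiacetic acid | CC1C([N+]34CC(=O)O[B-]3(C#Cc3cc(OCc5ccccc5)c(OCc5ccccc5)c(OCc5ccccc5)c3)OC(=O)C4)CC2CC1C2(C)C
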